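**Retrosynthetic overview**

1. Last disconnections: 19 benzyl ethers and a C8 bromine (hydrogenolysis), both gallate esters, then the middle C4–bottom C8 bond (C4 cation from a 4-alkoxy ether, captured by penta-O-benzylcatechin).
2. Feature used: top-unit C4 is a methine joining two phloroglucinol rings, ring A of the top unit (which carries O1 ortho to C4a) and C6 of middle ring A. C4a–C4 with O1 is therefore an o-quinone methide, and C3–C2 is an α-oxygenated acetaldehyde.
3. Key disconnection: C3–C4 and O1–C2 of top ring C, by enamine addition of silyloxyacetaldehyde to the o-quinone methide from a benzhydrol on middle C6; ring C closes as a 3,4-trans lactol.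
4. Precursor: (−)-epicatechin is benzylated, 3-O-silylated, brominated at C8 and iodinated at C6. Selective I/Mg exchange and addition to an O-allyl salicylaldehyde fix the 4→6 connectivity.
5. Ring order: rings A and C of the middle and bottom units come from the chiral pool, and top ring A arrives with the aldehyde. Top ring C is closed in the key step, reopened by Felkin aryl addition (ring B, C2) and reclosed at O1–C2 by SN2 (Mitsunobu), because hydride reduction of a 2-aryl oxocarbenium ion is expected to be steered anti to the axial C4 aryl group (2,4-cis).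

Key step: step 9

Assumption: the carbinol epimers of 10 and 11 and the anomers of 15 are carried on as mixtures, because these centres become planar (methide) or are opened (aldehyde) in the following step.

**Route**

Step 1
Reactants: 1 (−)-epicatechin
Product: 2 5,7,3',4'-tetra-O-benzyl-(−)-epicatechin
Conditions: BnBr (4.4 equiv), K2CO3, DMF, 0 °C → rt
Reagents that add atoms: benzyl bromide, BrCc1ccccc1
Why: Williamson etherification in which carbonate deprotonates only the four phenols, so the aliphatic 3-OH stays free and no stereocentre is touched.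

Step 2
Reactants: 2 5,7,3',4'-tetra-O-benzyl-(−)-epicatechin
Product: 3 3-O-tert-butyldimethylsilyl-5,7,3',4'-tetra-O-benzyl-epicatechin
Conditions: TBSCl, imidazole, DMF, rt
Reagents that add atoms: tert-butyldimethylsilyl chloride, CC(C)(C)[Si](C)(C)Cl
Why: Standard imidazole-promoted silylation of the secondary alcohol, giving an ether that survives organomagnesium reagents, weak acid and Mitsunobu conditions and is removed by fluoride.

Step 3
Reactants: 3 3-O-TBS-5,7,3',4'-tetra-O-benzyl-epicatechin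
Product: 4 8-bromo-3-O-TBS-5,7,3',4'-tetra-O-benzyl-epicatechin
Conditions: NBS (1.0 equiv), CH2Cl2, −78 °C → 0 °C
Reagents that add atoms: N-bromosuccinimide, O=C1CCC(=O)N1Br
Why: Electrophilic aromatic bromination, which in 5,7-di-O-benzyl flavans goes to C8; the bromine blocks C8 against iodination, against electrophiles in steps 9 and 15, and leaves in step 18.

Step 4
Reactants: 4 8-bromo-3-O-TBS-5,7,3',4'-tetra-O-benzyl-epicatechin
Product: 5 8-bromo-6-iodo-3-O-TBS-5,7,3',4'-tetra-O-benzyl-epicatechin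
Conditions: NIS (1.2 equiv), DMF, rt, dark
Reagents that add atoms: N-iodosuccinimide, O=C1CCC(=O)N1I
Why: Electrophilic aromatic iodination at C6, the only free ring A position and still activated by three ortho/para oxygens; iodine is chosen so that the later metalation distinguishes C6 from C8.

Step 5
Reactants: 6 2,4,6-trihydroxybenzaldehyde
Product: 7 4,6-bis(benzyloxy)-2-hydroxybenzaldehyde
Conditions: BnBr (2.1 equiv), K2CO3 (2.2 equiv), DMF, rt
Reagents that add atoms: benzyl bromide, BrCc1ccccc1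
Why: Williamson etherification that takes the para and one ortho phenol, while the second ortho hydroxyl is hydrogen-bonded to the formyl group and is the least nucleophilic.

Step 6
Reactants: 7 4,6-bis(benzyloxy)-2-hydroxybenzaldehyde
Product: 8 2-(allyloxy)-4,6-bis(benzyloxy)benzaldehyde
Conditions: allyl bromide, K2CO3, DMF, 60 °C
Reagents that add atoms: allyl bromide, C=CCBr
Why: Williamson allylation of the chelated phenol under slightly forcing conditions, giving a phenol mask removable under neutral palladium catalysis in the presence of benzyl and silyl ethers.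

Step 7
Reactants: 5 8-bromo-6-iodo-3-O-TBS-5,7,3',4'-tetra-O-benzyl-epicatechin; 8 2-(allyloxy)-4,6-bis(benzyloxy)benzaldehyde
Product: 10 [2-(allyloxy)-4,6-bis(benzyloxy)phenyl](8-bromo-3-O-TBS-tetra-O-benzyl-epicatechin-6-yl)methanol (carbinol epimers), via arylmagnesium chloride 9 (not isolated)
Conditions: iPrMgCl·LiCl (1.1 equiv), THF, −20 °C → 0 °C; then 8 (1.3 equiv), −20 °C → rt; aq. NH4Cl
Reagents that add atoms: none
Why: Iodine–magnesium exchange is far faster at C–I than at the C8–Br bond, and the resulting 2,6-dialkoxyaryl Grignard reagent adds 1,2 to the aldehyde, so the 4→6 connectivity is fixed by the position of the iodine; the new carbinol centre is not controlled and need not be.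

Step 8
Reactants: 10 O-allyl benzhydrol
Product: 11 [4,6-bis(benzyloxy)-2-hydroxyphenyl](8-bromo-3-O-TBS-tetra-O-benzyl-epicatechin-6-yl)methanol (carbinol epimers)
Conditions: Pd(PPh3)4 (5 mol %), morpholine (3 equiv), THF, rt
Reagents that add atoms: none
Why: Tsuji–Trost deallylation in which zerovalent palladium ionises the aryl allyl ether and morpholine traps the π-allyl complex; the medium stays basic, so the acid-labile benzhydrol, the silyl and benzyl ethers and the hindered aryl bromide are untouched.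

Step 9
Reactants: 11 o-hydroxybenzhydrol on C6 of the 8-bromo-3-O-silyl epicatechin; 12 (tert-butyldimethylsilyloxy)acetaldehyde
Product: 15 3,4-trans 3-silyloxy-4-(epicatechin-6-yl)chroman-2-ol (3R; anomers), via o-quinone methide 13 (not isolated), via open-chain aldehyde 14 (not isolated)
Conditions: (S)-α,α-diphenylprolinol trimethylsilyl ether (20 mol %), PhCO2H (20 mol %), 12 (3 equiv), CH2Cl2, 0 °C → rt
Reagents that add atoms: none
Why: Benzoic acid dehydrates the doubly benzylic ortho-hydroxy carbinol to o-quinone methide 13 (only top ring A has a free phenol, so only it can become the methide) while the amine turns 12 into its E-enamine. The enamine carbon (future C3) adds to the methide carbon (future C4) and re-aromatises the ring; hydrolysis of the iminium ion gives aldehyde 14, and the phenol closes on the carbonyl carbon in a 6-exo-trig hemiacetalisation that forms O1–C2 and top ring C. The closest known reaction type is the diarylprolinol silyl ether-catalysed formal [4+2] of aldehydes with o-quinone methides generated in situ from o-hydroxybenzhydrols, which gives trans-3,4-disubstituted chroman-2-ols. C3 is set by the catalyst: the CPh2OTMS group of the (S)-amine shields one face of the anti E-enamine and attack on the open face gives 3R. C4 is set relative to C3 by the staggered approach of enamine and methide that leads to the 3,4-trans lactol, and C2 stays an anomer mixture. The step needs C–C bond formation at a very stabilised, hindered cation without arene alkylation, which the high nucleophilicity of the enamine and the bromine at C8 (no free nucleophilic position on the middle ring) should secure.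

Step 10
Reactants: 15 3,4-trans lactol; 16 4-bromo-1,2-bis(benzyloxy)benzene
Product: 19 (1S,2R)-1-[3,4-bis(benzyloxy)phenyl]-2-silyloxy-3-[4,6-bis(benzyloxy)-2-hydroxyphenyl]-3-(epicatechin-6-yl)propan-1-ol (1,2-anti), via aryl Grignard reagent 17 (not isolated), via ring-opened magnesium phenoxide aldehyde 18 (not isolated)
Conditions: 16, Mg, THF, rt (gives 17, 3.5 equiv); add 15, −78 °C → 0 °C; aq. NH4Cl
Reagents that add atoms: none
Why: Grignard addition to a lactol, in which the first equivalent of 17 deprotonates 15, the magnesium lactolate opens to the magnesium phenoxide aldehyde 18, and aryl addition to its carbonyl group follows the polar Felkin–Anh model (C–OSi bond anti to the nucleophile, which passes the α-hydrogen and not the diarylmethyl group), giving the 1,2-anti (1S) carbinol.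

Step 11
Reactants: 19 anti phenol–carbinol
Product: 20 3-O-TBS-tetra-O-benzyl-epicatechin-(4β→6)-8-bromo-3-O-TBS-tetra-O-benzyl-epicatechin
Conditions: PPh3, DIAD, THF, 0 °C → rt
Reagents that add atoms: none
Why: Intramolecular Mitsunobu etherification (6-exo-tet) in which the phenol displaces the oxyphosphonium of the benzylic alcohol with inversion, turning the 1S carbinol into 2R and so giving the 2,3-cis, 2,4-trans ring C without any acid or hydride step.

Step 12
Reactants: 20 protected top–middle dimer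
Product: 21 dimer 20 carrying a 4β-(2-ethoxyethoxy) group on the middle unit
Conditions: DDQ (2 equiv), 2-ethoxyethanol (5 equiv), CH2Cl2, rt
Reagents that add atoms: 2-ethoxyethanol, CCOCCO
Why: DDQ-mediated benzylic hydride abstraction at the only CH2 conjugated to a phloroglucinol-type ring (middle C4) gives a cation stabilised by the 5-, 7- and 1-oxygens, which the alcohol traps anti to the 3-silyloxy group; the top C4–H is a hindered methine lying in the plane of ring A and should be slow to react.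

Step 13
Reactants: 22 (+)-catechin
Product: 23 5,7,3',4'-tetra-O-benzyl-(+)-catechin
Conditions: BnBr (4.4 equiv), K2CO3, DMF, 0 °C → rt
Reagents that add atoms: benzyl bromide, BrCc1ccccc1
Why: Williamson etherification of the four phenols only, as in step 1.

Step 14
Reactants: 23 5,7,3',4'-tetra-O-benzyl-(+)-catechin
Product: 24 3,5,7,3',4'-penta-O-benzyl-(+)-catechin
Conditions: NaH, BnBr, DMF, 0 °C → rt
Reagents that add atoms: benzyl bromide, BrCc1ccccc1
Why: Williamson etherification of the secondary alkoxide, so that the bottom 3-OH stays masked during the double galloylation and is freed only in the last step.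

Step 15
Reactants: 21 4-alkoxy dimer; 24 penta-O-benzyl-(+)-catechin
Product: 25 fully protected trimer, top–(4β→6)–middle–(4β→8)–bottom
Conditions: 24 (4 equiv), TMSOTf (0.5 equiv), CH2Cl2, −78 °C; Et3N quench
Reagents that add atoms: none
Why: Lewis-acid ionisation of the C4 ether to the flavan-4-yl cation and Friedel–Crafts capture by C8 of 24, its most nucleophilic position, on the face anti to the 3-silyloxy and 2-aryl groups (4β, 3,4-trans); the excess of 24 outcompetes the free ring A positions of the top unit.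

Step 16
Reactants: 25 protected trimer
Product: 26 trimer with free 3-OH on the top and middle units
Conditions: TBAF (6 equiv), THF, rt → 45 °C
Reagents that add atoms: none
Why: Fluoride cleavage of both secondary silyl ethers, done before esterification so that no ester is exposed to fluoride; benzyl ethers and the aryl bromide are inert.

Step 17
Reactants: 26 trimer diol; 27 3,4,5-tris(benzyloxy)benzoic acid
Product: 28 3,3''-bis-O-(tri-O-benzylgalloyl) protected trimer
Conditions: 27 (6 equiv), DCC, DMAP, CH2Cl2, rt → 40 °C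
Reagents that add atoms: none
Why: Steglich esterification of the two axial 3-hydroxyls, the only free hydroxyls because the bottom 3-OH is a benzyl ether.

Step 18
Reactants: 28 protected digallate
Product: 29 CNP0112921.1 (target)
Conditions: H2 (1 atm), Pd(OH)2/C, THF/MeOH/H2O, rt
Reagents that add atoms: none
Why: Hydrogenolysis of all 19 benzyl ethers together with hydrodebromination at C8 of the middle unit, conditions that leave the gallate esters, the interflavan bonds and all stereocentres unchanged.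

**Compound list**

1 | (−)-epicatechin | O[C@@H]1Cc2c(O)cc(O)cc2O[C@@H]1c1ccc(O)c(O)c1 | starting material
2 | 5,7,3',4'-tetra-O-benzyl-(−)-epicatechin (2R,3R) | O[C@@H]1Cc2c(OCc9ccccc9)cc(OCc9ccccc9)cc2O[C@@H]1c1ccc(OCc9ccccc9)c(OCc9ccccc9)c1 | intermediate
3 | 3-O-TBS-5,7,3',4'-tetra-O-benzyl-epicatechin | CC(C)(C)[Si](C)(C)O[C@@H]1Cc2c(OCc9ccccc9)cc(OCc9ccccc9)cc2O[C@@H]1c1ccc(OCc9ccccc9)c(OCc9ccccc9)c1 | intermediate
4 | 8-bromo-3-O-TBS-5,7,3',4'-tetra-O-benzyl-epicatechin | CC(C)(C)[Si](C)(C)O[C@@H]1Cc2c(OCc9ccccc9)cc(OCc9ccccc9)c(Br)c2O[C@@H]1c1ccc(OCc9ccccc9)c(OCc9ccccc9)c1 | intermediate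
5 | 8-bromo-6-iodo-3-O-TBS-5,7,3',4'-tetra-O-benzyl-epicatechin | CC(C)(C)[Si](C)(C)O[C@@H]1Cc2c(OCc9ccccc9)c(I)c(OCc9ccccc9)c(Br)c2O[C@@H]1c1ccc(OCc9ccccc9)c(OCc9ccccc9)c1 | intermediate
6 | 2,4,6-trihydroxybenzaldehyde | O=Cc1c(O)cc(O)cc1O | starting material
7 | 4,6-bis(benzyloxy)-2-hydroxybenzaldehyde | O=Cc1c(O)cc(OCc9ccccc9)cc1OCc9ccccc9 | intermediate
8 | 2-(allyloxy)-4,6-bis(benzyloxy)benzaldehyde | O=Cc1c(OCC=C)cc(OCc9ccccc9)cc1OCc9ccccc9 | intermediate
9 | (8-bromo-3-O-TBS-tetra-O-benzyl-epicatechin-6-yl)magnesium chloride, not isolated | CC(C)(C)[Si](C)(C)O[C@@H]1Cc2c(OCc9ccccc9)c([Mg]Cl)c(OCc9ccccc9)c(Br)c2O[C@@H]1c1ccc(OCc9ccccc9)c(OCc9ccccc9)c1 | intermediate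
10 | [2-(allyloxy)-4,6-bis(benzyloxy)phenyl](8-bromo-3-O-TBS-tetra-O-benzyl-epicatechin-6-yl)methanol, carbinol epimers | C=CCOc2cc(OCc9ccccc9)cc(OCc9ccccc9)c2C(O)c3c(OCc9ccccc9)c(Br)c4c(c3OCc9ccccc9)C[C@@H](O[Si](C)(C)C(C)(C)C)[C@@H](c7ccc(OCc9ccccc9)c(OCc9ccccc9)c7)O4 | intermediate
11 | [4,6-bis(benzyloxy)-2-hydroxyphenyl](8-bromo-3-O-TBS-tetra-O-benzyl-epicatechin-6-yl)methanol, carbinol epimers (key-step precursor) | Oc2cc(OCc9ccccc9)cc(OCc9ccccc9)c2C(O)c3c(OCc9ccccc9)c(Br)c4c(c3OCc9ccccc9)C[C@@H](O[Si](C)(C)C(C)(C)C)[C@@H](c7ccc(OCc9ccccc9)c(OCc9ccccc9)c7)O4 | intermediate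
12 | (tert-butyldimethylsilyloxy)acetaldehyde | O=CCO[Si](C)(C)C(C)(C)C | starting material
13 | o-quinone methide from 11 (3,5-bis(benzyloxy)-6-(epicatechin-6-ylmethylidene)cyclohexa-2,4-dienone), not isolated | O=C2C=C(OCc9ccccc9)C=C(OCc9ccccc9)C2=Cc3c(OCc9ccccc9)c(Br)c4c(c3OCc9ccccc9)C[C@@H](O[Si](C)(C)C(C)(C)C)[C@@H](c7ccc(OCc9ccccc9)c(OCc9ccccc9)c7)O4 | intermediate
14 | (2R)-2-silyloxy-3-[4,6-bis(benzyloxy)-2-hydroxyphenyl]-3-(epicatechin-6-yl)propanal, open form of 15, not isolated | CC(C)(C)[Si](C)(C)O[C@@H](C=O)[C@@H](c3c(OCc9ccccc9)c(Br)c4c(c3OCc9ccccc9)C[C@@H](O[Si](C)(C)C(C)(C)C)[C@@H](c7ccc(OCc9ccccc9)c(OCc9ccccc9)c7)O4)c2c(OCc9ccccc9)cc(OCc9ccccc9)cc2O | intermediate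
15 | (3R)-5,7-bis(benzyloxy)-3-(TBS-oxy)-4-(8-bromo-3-O-TBS-tetra-O-benzyl-epicatechin-6-yl)chroman-2-ol, 3,4-trans, anomers (key-step product) | CC(C)(C)[Si](C)(C)O[C@@H]1[C@@H](c3c(OCc9ccccc9)c(Br)c4c(c3OCc9ccccc9)C[C@@H](O[Si](C)(C)C(C)(C)C)[C@@H](c7ccc(OCc9ccccc9)c(OCc9ccccc9)c7)O4)c2c(OCc9ccccc9)cc(OCc9ccccc9)cc2OC1O | intermediate
16 | 4-bromo-1,2-bis(benzyloxy)benzene | Brc1ccc(OCc9ccccc9)c(OCc9ccccc9)c1 | starting material
17 | [3,4-bis(benzyloxy)phenyl]magnesium bromide, not isolated | Br[Mg]c1ccc(OCc9ccccc9)c(OCc9ccccc9)c1 | intermediate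
18 | bromomagnesium phenoxide of aldehyde 14 (ring-opened magnesium lactolate of 15), not isolated | CC(C)(C)[Si](C)(C)O[C@@H](C=O)[C@@H](c3c(OCc9ccccc9)c(Br)c4c(c3OCc9ccccc9)C[C@@H](O[Si](C)(C)C(C)(C)C)[C@@H](c7ccc(OCc9ccccc9)c(OCc9ccccc9)c7)O4)c2c(OCc9ccccc9)cc(OCc9ccccc9)cc2O[Mg]Br | intermediate
19 | (1S,2R)-1-[3,4-bis(benzyloxy)phenyl]-2-(TBS-oxy)-3-[4,6-bis(benzyloxy)-2-hydroxyphenyl]-3-(8-bromo-3-O-TBS-tetra-O-benzyl-epicatechin-6-yl)propan-1-ol, 1,2-anti | CC(C)(C)[Si](C)(C)O[C@@H]([C@@H](O)c5ccc(OCc9ccccc9)c(OCc9ccccc9)c5)[C@@H](c3c(OCc9ccccc9)c(Br)c4c(c3OCc9ccccc9)C[C@@H](O[Si](C)(C)C(C)(C)C)[C@@H](c7ccc(OCc9ccccc9)c(OCc9ccccc9)c7)O4)c2c(OCc9ccccc9)cc(OCc9ccccc9)cc2O | intermediate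
20 | 3-O-TBS-tetra-O-benzyl-epicatechin-(4β→6)-8-bromo-3-O-TBS-tetra-O-benzyl-epicatechin (top unit 2R,3R, 2,3-cis, 3,4-trans) | CC(C)(C)[Si](C)(C)O[C@@H]1[C@@H](c3c(OCc9ccccc9)c(Br)c4c(c3OCc9ccccc9)C[C@@H](O[Si](C)(C)C(C)(C)C)[C@@H](c7ccc(OCc9ccccc9)c(OCc9ccccc9)c7)O4)c2c(OCc9ccccc9)cc(OCc9ccccc9)cc2O[C@@H]1c1ccc(OCc9ccccc9)c(OCc9ccccc9)c1 | intermediate
21 | dimer 20 with 4β-(2-ethoxyethoxy) on the middle unit (3,4-trans) | CC(C)(C)[Si](C)(C)O[C@@H]1[C@@H](c3c(OCc9ccccc9)c(Br)c4c(c3OCc9ccccc9)[C@H](OCCOCC)[C@@H](O[Si](C)(C)C(C)(C)C)[C@@H](c7ccc(OCc9ccccc9)c(OCc9ccccc9)c7)O4)c2c(OCc9ccccc9)cc(OCc9ccccc9)cc2O[C@@H]1c1ccc(OCc9ccccc9)c(OCc9ccccc9)c1 | intermediate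
22 | (+)-catechin | O[C@H]1Cc2c(O)cc(O)cc2O[C@@H]1c1ccc(O)c(O)c1 | starting material
23 | 5,7,3',4'-tetra-O-benzyl-(+)-catechin (2R,3S) | O[C@H]1Cc2c(OCc9ccccc9)cc(OCc9ccccc9)cc2O[C@@H]1c1ccc(OCc9ccccc9)c(OCc9ccccc9)c1 | intermediate
24 | 3,5,7,3',4'-penta-O-benzyl-(+)-catechin | C(c9ccccc9)O[C@H]1Cc2c(OCc9ccccc9)cc(OCc9ccccc9)cc2O[C@@H]1c1ccc(OCc9ccccc9)c(OCc9ccccc9)c1 | intermediate
25 | protected trimer | CC(C)(C)[Si](C)(C)O[C@@H]1[C@@H](c3c(OCc9ccccc9)c(Br)c4c(c3OCc9ccccc9)[C@H](c5c(OCc9ccccc9)cc(OCc9ccccc9)c6c5O[C@H](c8ccc(OCc9ccccc9)c(OCc9ccccc9)c8)[C@@H](OCc9ccccc9)C6)[C@@H](O[Si](C)(C)C(C)(C)C)[C@@H](c7ccc(OCc9ccccc9)c(OCc9ccccc9)c7)O4)c2c(OCc9ccccc9)cc(OCc9ccccc9)cc2O[C@@H]1c1ccc(OCc9ccccc9)c(OCc9ccccc9)c1 | intermediate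
26 | trimer 25 with both silyl ethers removed (free 3-OH on top and middle units) | O[C@@H]1[C@@H](c3c(OCc9ccccc9)c(Br)c4c(c3OCc9ccccc9)[C@H](c5c(OCc9ccccc9)cc(OCc9ccccc9)c6c5O[C@H](c8ccc(OCc9ccccc9)c(OCc9ccccc9)c8)[C@@H](OCc9ccccc9)C6)[C@@H](O)[C@@H](c7ccc(OCc9ccccc9)c(OCc9ccccc9)c7)O4)c2c(OCc9ccccc9)cc(OCc9ccccc9)cc2O[C@@H]1c1ccc(OCc9ccccc9)c(OCc9ccccc9)c1 | intermediate
27 | 3,4,5-tris(benzyloxy)benzoic acid | OC(=O)c1cc(OCc9ccccc9)c(OCc9ccccc9)c(OCc9ccccc9)c1 | starting material
28 | trimer 26 esterified at both free 3-OH groups with tri-O-benzylgalloyl | O=C(O[C@@H]1[C@@H](c3c(OCc9ccccc9)c(Br)c4c(c3OCc9ccccc9)[C@H](c5c(OCc9ccccc9)cc(OCc9ccccc9)c6c5O[C@H](c8ccc(OCc9ccccc9)c(OCc9ccccc9)c8)[C@@H](OCc9ccccc9)C6)[C@@H](OC(=O)c7cc(OCc9ccccc9)c(OCc9ccccc9)c(OCc9ccccc9)c7)[C@@H](c7ccc(OCc9ccccc9)c(OCc9ccccc9)c7)O4)c2c(OCc9ccccc9)cc(OCc9ccccc9)cc2O[C@@H]1c1ccc(OCc9ccccc9)c(OCc9ccccc9)c1)c1cc(OCc9ccccc9)c(OCc9ccccc9)c(OCc9ccccc9)c1 | intermediate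
29 | CNP0112921.1 | O=C(O[C@@H]1[C@@H](c2c(O)cc3c(c2O)[C@H](c2c(O)cc(O)c4c2O[C@H](c2ccc(O)c(O)c2)[C@@H](O)C4)[C@@H](OC(=O)c2cc(O)c(O)c(O)c2)[C@@H](c2ccc(O)c(O)c2)O3)c2c(O)cc(O)cc2O[C@@H]1c1ccc(O)c(O)c1)c1cc(O)c(O)c(O)c1 | target

**Step count**

Total step count: 18. Longest linear sequence: 14 steps from (−)-epicatechin (steps 1–4, 7–12, 15–18).

**Steps most likely to fail**

Step 9 (key step). The methide, stabilised by six oxygens and flanked by four ortho substituents, may react too slowly with the enamine. Self-aldol of 12 or erosion of the 3,4-trans selection could then take over. The fallback makes the C4–C6 bond by the classical flavan-4-yl cation route and sets out from 3 and 4. Compound 3 is oxidised with DDQ in the presence of 2-ethoxyethanol (CH2Cl2, rt) to 4β-(2-ethoxyethoxy)-3-O-TBS-5,7,3',4'-tetra-O-benzyl-epicatechin F1. F1 is ionised with TMSOTf (CH2Cl2, −78 °C) in the presence of an excess of bromide 4, whose only free ring A position is C6. Attack anti to the 3-silyloxy group should give the 4β→6 dimer directly, and the fallback returns to the route at 20; steps 4 and 7–11 are then not needed.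

Step 11. The oxyphosphonium of the electron-rich, hindered benzylic alcohol may ionise before the phenol attacks, which would cost the inversion, or it may not form at all. The fallback sets out from 19; the carbinol-epimer mixture from step 10 serves equally. MnO2 (CH2Cl2, rt) oxidises the benzylic alcohol to the aryl ketone F2, which equilibrates with its cyclic hemiketal. Et3SiH with TMSOTf (CH2Cl2, −78 °C) then ionises the hemiketal and delivers hydride to C2 (reductive etherification), returning at 20. Here the facial selectivity depends on the pseudo-axial 3-silyloxy group outweighing the pseudo-axial C4 aryl group, so a separation of C2 epimers has to be expected.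

Step 12. Hydride abstraction may occur at another benzylic C–H (C2–H of either unit, top C4–H), or the bromine-deactivated ring may not react. The fallback moves the oxidation to the monomer stage, where C4 oxidation with DDQ and an alcohol is routine, and carries the ether through; this is possible because none of steps 3–11 uses a Lewis acid. It sets out from 3, which is oxidised as above to the 4β-(2-ethoxyethoxy) ether F1. NBS then gives the 8-bromo-4β-(2-ethoxyethoxy) monomer F3, and NIS gives the 8-bromo-6-iodo-4β-(2-ethoxyethoxy) monomer F4. Exchange with iPrMgCl·LiCl and addition to 8 give the O-allyl benzhydrol carrying the 4β-(2-ethoxyethoxy) group F5. Pd(PPh3)4 with morpholine gives the o-hydroxybenzhydrol carrying the 4β-(2-ethoxyethoxy) group F6. The aminocatalytic reaction with 12, with benzoic acid kept at catalytic level so that the C4 ether is not ionised, gives the 3,4-trans lactol carrying the 4β-(2-ethoxyethoxy) group F7. Addition of 17 gives the anti phenol–carbinol carrying the 4β-(2-ethoxyethoxy) group F8. Mitsunobu closure then returns to the route at 21.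

Further compounds
F1 | step 9 | 4β-(2-ethoxyethoxy)-3-O-TBS-5,7,3',4'-tetra-O-benzyl-epicatechin | CC(C)(C)[Si](C)(C)O[C@@H]1[C@@H](OCCOCC)c2c(OCc9ccccc9)cc(OCc9ccccc9)cc2O[C@@H]1c1ccc(OCc9ccccc9)c(OCc9ccccc9)c1
F2 | step 11 | (2R)-1-[3,4-bis(benzyloxy)phenyl]-2-(TBS-oxy)-3-[4,6-bis(benzyloxy)-2-hydroxyphenyl]-3-(8-bromo-3-O-TBS-tetra-O-benzyl-epicatechin-6-yl)propan-1-one | CC(C)(C)[Si](C)(C)O[C@@H](C(=O)c5ccc(OCc9ccccc9)c(OCc9ccccc9)c5)[C@@H](c3c(OCc9ccccc9)c(Br)c4c(c3OCc9ccccc9)C[C@@H](O[Si](C)(C)C(C)(C)C)[C@@H](c7ccc(OCc9ccccc9)c(OCc9ccccc9)c7)O4)c2c(OCc9ccccc9)cc(OCc9ccccc9)cc2O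
F3 | step 12 | 8-bromo-4β-(2-ethoxyethoxy)-3-O-TBS-5,7,3',4'-tetra-O-benzyl-epicatechin | CC(C)(C)[Si](C)(C)O[C@@H]1[C@@H](OCCOCC)c2c(OCc9ccccc9)cc(OCc9ccccc9)c(Br)c2O[C@@H]1c1ccc(OCc9ccccc9)c(OCc9ccccc9)c1
F4 | step 12 | 8-bromo-6-iodo-4β-(2-ethoxyethoxy)-3-O-TBS-5,7,3',4'-tetra-O-benzyl-epicatechin | CC(C)(C)[Si](C)(C)O[C@@H]1[C@@H](OCCOCC)c2c(OCc9ccccc9)c(I)c(OCc9ccccc9)c(Br)c2O[C@@H]1c1ccc(OCc9ccccc9)c(OCc9ccccc9)c1
F5 | step 12 | O-allyl benzhydrol 10 carrying 4β-(2-ethoxyethoxy), carbinol epimers | C=CCOc2cc(OCc9ccccc9)cc(OCc9ccccc9)c2C(O)c3c(OCc9ccccc9)c(Br)c4c(c3OCc9ccccc9)[C@H](OCCOCC)[C@@H](O[Si](C)(C)C(C)(C)C)[C@@H](c7ccc(OCc9ccccc9)c(OCc9ccccc9)c7)O4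
F6 | step 12 | o-hydroxybenzhydrol 11 carrying 4β-(2-ethoxyethoxy), carbinol epimers | Oc2cc(OCc9ccccc9)cc(OCc9ccccc9)c2C(O)c3c(OCc9ccccc9)c(Br)c4c(c3OCc9ccccc9)[C@H](OCCOCC)[C@@H](O[Si](C)(C)C(C)(C)C)[C@@H](c7ccc(OCc9ccccc9)c(OCc9ccccc9)c7)O4
F7 | step 12 | 3,4-trans lactol 15 carrying 4β-(2-ethoxyethoxy), anomers | CC(C)(C)[Si](C)(C)O[C@@H]1[C@@H](c3c(OCc9ccccc9)c(Br)c4c(c3OCc9ccccc9)[C@H](OCCOCC)[C@@H](O[Si](C)(C)C(C)(C)C)[C@@H](c7ccc(OCc9ccccc9)c(OCc9ccccc9)c7)O4)c2c(OCc9ccccc9)cc(OCc9ccccc9)cc2OC1O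
F8 | step 12 | anti phenol–carbinol 19 carrying 4β-(2-ethoxyethoxy) | CC(C)(C)[Si](C)(C)O[C@@H]([C@@H](O)c5ccc(OCc9ccccc9)c(OCc9ccccc9)c5)[C@@H](c3c(OCc9ccccc9)c(Br)c4c(c3OCc9ccccc9)[C@H](OCCOCC)[C@@H](O[Si](C)(C)C(C)(C)C)[C@@H](c7ccc(OCc9ccccc9)c(OCc9ccccc9)c7)O4)c2c(OCc9ccccc9)cc(OCc9ccccc9)cc2O
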